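**Retrosynthetic overview**
- Target ring numbering: C1 (C=O), C2 (benzoyl), C3 (enol C–OH), C4 (quaternary, two prenyl groups), C5 (enol C–OH), C6 (prenyl). The benzoyl carbon, C2 and C3 with its oxygen form a 1,3-dicarbonyl unit that maps onto C3 (C=N), C4 and C5–O1 of a 3-phenylisoxazole.
- Last disconnection: the benzoyl enol is released from a 3-phenyl-1,2-benzoxazol-6(7H)-one by N–O cleavage with Mo(CO)6 and hydrolysis of the resulting enaminone.
- Key disconnection: the C6–C1 bond, closed by Dieckmann condensation of an isoxazole keto ester in which C4 is already quaternary and C6 is the only enolisable carbon.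
- The keto ester comes from ethyl 5-methyl-3-phenylisoxazole-4-carboxylate by lateral lithiation and acylation with the Weinreb amide of 5-methylhex-4-enoic acid (C4–C5 bond), then double C-prenylation at C4.
- Ring order: the isoxazole is bought; the six-membered carbocycle is the only ring formed (step 4); the isoxazole is opened last (steps 5 and 6).

Key step: step 4

Assumption (remark on the chemistry): compounds 10–12 are rapidly interconverting enol tautomers and each is drawn as one tautomer, the target as that of the given SMILES. The target has no stereocentre; the only stereocentre on the route is in the racemic, non-isolated intermediate 8.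

**Step 1**
Reactants: 1 5-methylhex-4-enoic acid
Product: 3 N-methoxy-N,5-dimethylhex-4-enamide, via acylimidazole 2 (not isolated)
Conditions: 1,1'-carbonyldiimidazole (CDI), CH2Cl2, rt; then MeNH(OMe)·HCl, rt
Reagents that add atoms: N,O-dimethylhydroxylamine hydrochloride, CNOC.Cl; 1,1'-carbonyldiimidazole, O=C(n1ccnc1)n1ccnc1 (its imidazole stays only in intermediate 2)
Why: CDI turns the acid into the acylimidazole, which the hydroxylamine aminolyses to the Weinreb amide (amide coupling), and the trisubstituted alkene is inert to both stages.

**Step 2**
Reactants: 4 ethyl 5-methyl-3-phenylisoxazole-4-carboxylate; 3 N-methoxy-N,5-dimethylhex-4-enamide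
Product: 6 ethyl 5-(6-methyl-2-oxohept-5-enyl)-3-phenylisoxazole-4-carboxylate, via lithiated isoxazole ester 5 (not isolated)
Conditions: LiN(iPr)2 (1.1 equiv), THF, −78 °C; then 3 (1.2 equiv), −78 → −20 °C; aq NH4Cl, cold
Reagents that add atoms: none
Why: The 5-methyl group is vinylogous to the 4-ester, so the amide base should give the lateral dienolate anion at −78 °C, which attacks the Weinreb amide through its exocyclic carbon (keeping the isoxazole aromatic) and stops at the chelated tetrahedral adduct until work-up (lateral metalation followed by Weinreb ketone synthesis).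

**Step 3**
Reactants: 6 ethyl 5-(6-methyl-2-oxohept-5-enyl)-3-phenylisoxazole-4-carboxylate; 7 prenyl bromide (1-bromo-3-methylbut-2-ene)
Product: 9 ethyl 5-[6-methyl-1,1-bis(3-methylbut-2-enyl)-2-oxohept-5-enyl]-3-phenylisoxazole-4-carboxylate, via monoprenylated keto ester 8 (not isolated)
Conditions: Cs2CO3 (3 equiv), 7 (2.5 equiv), MeCN, rt → 50 °C
Reagents that add atoms: none
Why: The methylene between the ketone and the 4-ethoxycarbonylisoxazol-5-yl ring is far more acidic than the C6 methylene, so Cs2CO3 should enolise only this site and the soft allylic bromide should C-alkylate it twice by SN2 substitution (exhaustive alkylation of an active methylene), after which the carbon carries no hydrogen and the weak base cannot touch C6.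

**Step 4**
Reactants: 9 ethyl 5-[6-methyl-1,1-bis(3-methylbut-2-enyl)-2-oxohept-5-enyl]-3-phenylisoxazole-4-carboxylate
Product: 10 4-hydroxy-3-phenyl-5,7,7-tris(3-methylbut-2-enyl)-1,2-benzoxazol-6(7H)-one
Conditions: LiN(SiMe3)2 (2.5 equiv), THF, −78 °C → rt; then 1 M HCl, 0 °C
Reagents that add atoms: none
Why: LiN(SiMe3)2 removes a proton from C6, the only enolisable carbon of 9 (C4 is quaternary and the isoxazole has no ring hydrogen), and the lithium enolate adds to the ester carbonyl on isoxazole C4 (target C1) to form the C6–C1 bond; loss of ethoxide gives the fused 1,3-diketone, which the second equivalent of base converts into its delocalised enolate, the thermodynamic sink that makes the condensation irreversible. This is a Dieckmann (intramolecular Claisen) condensation of a ketone enolate onto an ortho heteroaryl ester, the reaction type used to make cyclic 1,3-diones fused to arenes and to isoxazoles. The six-membered carbocycle closes in a 6-(enolexo)-exo-trig mode and no stereocentre is created, because C6 ends as an sp2 enol carbon. The step needs C-acylation over O-acylation and ring closure over retro-Claisen cleavage of the C4–C5 bond: any enol lactone from O-attack is reopened by the liberated ethoxide and funnels to the C-acylated enolate, while the hindered, non-nucleophilic amide base and the neopentyl-type shielding of the C5 carbonyl suppress nucleophilic attack at the ketone. The 3-phenyl group rules out base-induced isoxazole fragmentation, which requires a hydrogen at isoxazole C3.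

**Step 5**
Reactants: 10 4-hydroxy-3-phenyl-5,7,7-tris(3-methylbut-2-enyl)-1,2-benzoxazol-6(7H)-one
Product: 11 2-[amino(phenyl)methylidene]-5-hydroxy-4,6,6-tris(3-methylbut-2-enyl)cyclohex-4-ene-1,3-dione
Conditions: Mo(CO)6 (1 equiv), MeCN–H2O (10:1), 80 °C
Reagents that add atoms: none
Why: Zerovalent molybdenum should insert into the weak N–O bond and water supplies the two hydrogens, giving the push-pull enaminone (reductive ring opening of an isoxazole) under non-hydrogenating conditions that leave the three trisubstituted alkenes untouched.

**Step 6**
Reactants: 11 2-[amino(phenyl)methylidene]-5-hydroxy-4,6,6-tris(3-methylbut-2-enyl)cyclohex-4-ene-1,3-dione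
Product: 12 2-benzoyl-3,5-dihydroxy-4,4,6-tris(3-methylbut-2-enyl)cyclohexa-2,5-dien-1-one (CNP0210463.0)
Conditions: 2 M NaOH (aq), EtOH, 60 °C, argon; then 1 M HCl, 0 °C, to pH 2
Reagents that add atoms: water, O (delivered as hydroxide from aqueous NaOH, [Na+].[OH-])
Why: Hydroxide should add to the amino-bearing carbon of the vinylogous amide and expel ammonia (addition–elimination hydrolysis of an enaminodione), base being chosen over hot acid because strong acid would cyclise the prenyl groups onto the enol oxygens, and the product stays protected as its delocalised dianion until the cold acidification.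

**Compound list**
1 | 5-methylhex-4-enoic acid | CC(C)=CCCC(=O)O | starting material
2 | 1-(imidazol-1-yl)-5-methylhex-4-en-1-one (acylimidazole) | CC(C)=CCCC(=O)n1ccnc1 | intermediate
3 | N-methoxy-N,5-dimethylhex-4-enamide | CON(C)C(=O)CCC=C(C)C | intermediate
4 | ethyl 5-methyl-3-phenylisoxazole-4-carboxylate | CCOC(=O)c1c(-c2ccccc2)noc1C | starting material
5 | ethyl 5-(lithiomethyl)-3-phenylisoxazole-4-carboxylate | [Li]Cc1onc(-c2ccccc2)c1C(=O)OCC | intermediate
6 | ethyl 5-(6-methyl-2-oxohept-5-enyl)-3-phenylisoxazole-4-carboxylate | CCOC(=O)c1c(-c2ccccc2)noc1CC(=O)CCC=C(C)C | intermediate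
7 | prenyl bromide (1-bromo-3-methylbut-2-ene) | CC(C)=CCBr | starting material
8 | ethyl 5-[6-methyl-1-(3-methylbut-2-enyl)-2-oxohept-5-enyl]-3-phenylisoxazole-4-carboxylate (racemic) | CCOC(=O)c1c(-c2ccccc2)noc1C(CC=C(C)C)C(=O)CCC=C(C)C | intermediate
9 | ethyl 5-[6-methyl-1,1-bis(3-methylbut-2-enyl)-2-oxohept-5-enyl]-3-phenylisoxazole-4-carboxylate | CCOC(=O)c1c(-c2ccccc2)noc1C(CC=C(C)C)(CC=C(C)C)C(=O)CCC=C(C)C | intermediate
10 | 4-hydroxy-3-phenyl-5,7,7-tris(3-methylbut-2-enyl)-1,2-benzoxazol-6(7H)-one | O=C1C(CC=C(C)C)=C(O)c2c(-c3ccccc3)noc2C1(CC=C(C)C)CC=C(C)C | intermediate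
11 | 2-[amino(phenyl)methylidene]-5-hydroxy-4,6,6-tris(3-methylbut-2-enyl)cyclohex-4-ene-1,3-dione | NC(c1ccccc1)=C1C(=O)C(CC=C(C)C)=C(O)C(CC=C(C)C)(CC=C(C)C)C1=O | intermediate
12 | 2-benzoyl-3,5-dihydroxy-4,4,6-tris(3-methylbut-2-enyl)cyclohexa-2,5-dien-1-one | CC(C)=CCC1=C(O)C(CC=C(C)C)(CC=C(C)C)C(O)=C(C(=O)c2ccccc2)C1=O | target

**Step count**
Total steps: 6. Longest linear sequence: 6 steps (1 → 3 → 6 → 9 → 10 → 11 → 12); the isoxazole ester 4 enters at step 2 and prenyl bromide 7 at step 3.

**Steps most likely to fail**

Step 4 (key step). The C6 enolate may fail to reach the ester carbonyl, which is shielded by the phenyl group and by quaternary C4, or alkoxide attack at the C5 ketone may cleave the C4–C5 bond (retro-Claisen) faster than the ring closes. The fallback closes the ring before the quaternary centre exists. It sets out from ketone 6: excess LiN(SiMe3)2 in THF (or NaH in THF) should form the dianion, whose C6 terminus condenses with the ester, and the resulting diketone aromatises to 5-(3-methylbut-2-enyl)-3-phenyl-1,2-benzoxazole-4,6-diol F1. This is the usual cyclisation of ortho-(2-oxoalkyl) aryl esters to 1,3-dihydroxyarenes. Dearomative C-prenylation with prenyl bromide 7 and NaOMe in MeOH–toluene at 0 °C, the method by which acylphloroglucinols are converted into lupulone-type triprenyl dienones, should pass through 5,7-bis(3-methylbut-2-enyl)-3-phenyl-1,2-benzoxazole-4,6-diol F2 and give benzisoxazolone 10, where the route is rejoined. If the second alkylation falls on C5 instead of C7, the isomer 6-hydroxy-5,5,7-tris(3-methylbut-2-enyl)-3-phenyl-1,2-benzoxazol-4(5H)-one F3 would form. It needs no separation, because N–O cleavage under the conditions of step 5 converts it into the same enaminone 11: once the isoxazole is open, the two carbonyl groups flanking C2 are equivalent.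

Step 3. In the second alkylation the hindered, delocalised enolate may be alkylated on oxygen (with later sigmatropic shift to a reverse-prenyl isomer), or the enolate oxygen may lactonise onto the neighbouring ester. The fallback replaces SN2 alkylation by Tsuji–Trost allylation under neutral conditions. It sets out from 6 and returns at 9, passing through 8. Methyl 3-methylbut-2-enyl carbonate F4 (from 3-methylbut-2-en-1-ol and methyl chloroformate, pyridine) and catalytic Pd(PPh3)4 (zerovalent palladium) in THF at 50 °C generate methoxide and the 1,1-dimethylallyl palladium cation in situ. The stabilised enolate should attack the unsubstituted allyl terminus to give the linear prenyl group, and any O-allyl ether re-ionises under the catalyst, so the C-allylated product accumulates.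

Step 2. The lithiated ester may self-condense, or proton transfer between the anion and the amide or the ketone product may stall the acylation at partial conversion. The fallback replaces acylation by aldol addition and oxidation. It sets out from Weinreb amide 3, which iBu2AlH in THF at −78 °C should reduce to 5-methylhex-4-enal F5. The lithiated ester 5 (from 4 and LiN(iPr)2, −78 °C) should add rapidly and irreversibly to F5; a quench with acetic acid at −78 °C, before the alkoxide can lactonise onto the ester, should give ethyl 5-(2-hydroxy-6-methylhept-5-enyl)-3-phenylisoxazole-4-carboxylate F6 (racemic). Dess–Martin periodinane in CH2Cl2 with NaHCO3 should oxidise it to ketone 6, where the route is rejoined.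

**Further compounds**
F1 | step 4 | 5-(3-methylbut-2-enyl)-3-phenyl-1,2-benzoxazole-4,6-diol | CC(C)=CCc1c(O)cc2onc(-c3ccccc3)c2c1O
F2 | step 4 | 5,7-bis(3-methylbut-2-enyl)-3-phenyl-1,2-benzoxazole-4,6-diol | CC(C)=CCc1c(O)c(CC=C(C)C)c2onc(-c3ccccc3)c2c1O
F3 | step 4 | 6-hydroxy-5,5,7-tris(3-methylbut-2-enyl)-3-phenyl-1,2-benzoxazol-4(5H)-one | O=C1c2c(-c3ccccc3)noc2C(CC=C(C)C)=C(O)C1(CC=C(C)C)CC=C(C)C
F4 | step 3 | methyl 3-methylbut-2-enyl carbonate | COC(=O)OCC=C(C)C
F5 | step 2 | 5-methylhex-4-enal | CC(C)=CCCC=O
F6 | step 2 | ethyl 5-(2-hydroxy-6-methylhept-5-enyl)-3-phenylisoxazole-4-carboxylate (racemic) | CCOC(=O)c1c(-c2ccccc2)noc1CC(O)CCC=C(C)C
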